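The route rests on cutting the alkyl C–O bond O1′–C5′ of the butenolide. In the key step the carboxylate of a (Z)-γ,δ-cis-epoxy enoate opens its own epoxide at C5′ (5-exo-tet, inversion): one stereospecific operation closes the furanone ring and releases the C15 hydroxyl. It exploits the syn C15–OH/C5′–O pair that sits next to the Z-locked C3′=C4′ bond of that ring. Both centres come from a single reagent-controlled γ-chloroallylboration of a labdane enal, and a temporary δ-lactone made by ring-closing metathesis fixes the Z geometry. The decalin is bought as (+)-larixol; its 6α-oxygen relays an oxygen atom to C18, which makes C4 stereogenic.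

Key step: step 13

Numbering: labdane numbers are used for the decalin and the chain up to the carbinol carbon C15 (C16 = CH3 on C13, C17 = exocyclic CH2, C18 = 4α-CH2O, C19 = 4β-CH3, C20 = CH3 on C10). The furanone atoms are O1′, C2′(=O), C3′, C4′(CH3), C5′. All compounds belong to the normal labdane series (5α-H, 9α-H, 10β-CH3).

Assumption: (+)-larixol, a labdane sold as an isolated natural product, is taken as commercially available.

Step 1
Reactants: 1 (+)-larixol
Product: 2 6α-hydroxy-14,15-dinorlabd-8(17)-en-13-one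
Conditions: KMnO4, BnEt3NCl (cat.), CH2Cl2–H2O, 0 °C
Reagents that add atoms: none
Why: Permanganate oxidative cleavage (dihydroxylation, then glycol and α-hydroxy-acid fission) should degrade the open monosubstituted vinyl carbinol to the C13 methyl ketone faster than it attacks the hindered C8(17) methylene or the flanked equatorial 6α-OH; no stereocentre is formed.

Step 2
Reactants: 2 6α-hydroxy-14,15-dinorlabd-8(17)-en-13-one
Product: 3 6α-nitrite ester of 2
Conditions: t-BuONO (excess), CH2Cl2, 0 °C → rt, dark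
Reagents that add atoms: tert-butyl nitrite, CC(C)(C)ON=O
Why: O-Nitrosation by alkyl nitrite exchange (transnitrosation) needs neither acid nor NOCl, so the alkene and the ketone should stay untouched and C6 keeps its configuration.

Step 3
Reactants: 3 6α-nitrite ester of 2
Product: 4 6α-hydroxy-18-nitrooxy-14,15-dinorlabd-8(17)-en-13-one
Conditions: hν (365 nm), O2 (slow stream), PhCF3, 10 °C
Reagents that add atoms: dioxygen, O=O
Why: In this Barton nitrite photolysis (oxygen-trapping variant), O–NO homolysis gives the 6α-alkoxyl radical, whose equatorial C–O bond runs parallel to the equatorial C4–C18 bond, so 1,5-hydrogen transfer through a six-membered chair should take H from C18 only; O2/NO capture then gives the nitrate, and this proximity fixes the new C4 stereocentre (4α-CH2O, 4β-CH3).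

Step 4
Reactants: 4 6α-hydroxy-18-nitrooxy-14,15-dinorlabd-8(17)-en-13-one
Product: 5 6α,18-dihydroxy-14,15-dinorlabd-8(17)-en-13-one
Conditions: Zn, AcOH–THF, rt
Reagents that add atoms: none
Why: Dissolving-metal reduction cleaves the O–N bond of a nitrate ester and should leave the ketone, the alkene and all stereocentres unchanged.

Step 5
Reactants: 5 6α,18-dihydroxy-14,15-dinorlabd-8(17)-en-13-one
Product: 6 6α,18-bis(tert-butyldimethylsilyloxy)-14,15-dinorlabd-8(17)-en-13-one
Conditions: TBSOTf, 2,6-lutidine, CH2Cl2, −78 → 0 °C; dilute aqueous acid wash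
Reagents that add atoms: tert-butyldimethylsilyl triflate, CC(C)(C)[Si](C)(C)OS(=O)(=O)C(F)(F)F
Why: Silyl triflate silylation is strong enough for the neopentyl primary and the hindered secondary alcohol, and the acid wash should return any silyl enol ether to the ketone.

Step 6
Reactants: 6 6α,18-bis(tert-butyldimethylsilyloxy)-14,15-dinorlabd-8(17)-en-13-one
Product: 8 terminal alkyne, 6α,18-bis(TBS-oxy) labd-8(17)-ene core with 9β-CH2CH2C≡CH, via enol diethyl phosphate 7 (not isolated)
Conditions: LDA, THF, −78 °C; ClP(O)(OEt)2, −78 °C → rt; LDA (2.3 equiv), −78 °C → rt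
Reagents that add atoms: diethyl chlorophosphate, CCOP(=O)(Cl)OCC (its atoms stay in 7 only)
Why: Kinetic enolisation at the methyl group, O-phosphorylation and base-induced β-elimination make up the standard methyl ketone to terminal alkyne conversion, which silyl ethers and the isolated alkene tolerate.

Step 7
Reactants: 8 terminal alkyne
Product: 10 (13E)-6α,18-bis(TBS-oxy)labda-8(17),13-dien-15-ol, via (E)-alkenyl(dimethyl)alane 9 (not isolated)
Conditions: Me3Al, Cp2ZrCl2 (cat.), CH2Cl2, 0 °C → rt; n-BuLi, THF, −78 °C; (CH2O)n, rt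
Reagents that add atoms: trimethylaluminium, C[Al](C)C; paraformaldehyde (as formaldehyde), C=O
Why: Negishi carboalumination adds CH3 and Al syn across the alkyne with Al at the terminus, and hydroxymethylation of the derived alanate with retention should give only the E-trisubstituted C13=C14 bond, the 1,1-disubstituted C8(17) alkene being inert.

Step 8
Reactants: 10 (13E)-6α,18-bis(TBS-oxy)labda-8(17),13-dien-15-ol
Product: 11 (13E)-6α,18-bis(TBS-oxy)labda-8(17),13-dien-15-al
Conditions: MnO2, CH2Cl2, rt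
Reagents that add atoms: none
Why: Manganese dioxide oxidation is selective for the allylic alcohol and should keep the E geometry.

Step 9
Reactants: 11 (13E)-6α,18-bis(TBS-oxy)labda-8(17),13-dien-15-al; 12 methallyl chloride
Product: 14 syn-chlorohydrin, (13E,15S)-15-[(1S)-1-chloro-2-methylprop-2-enyl]-6α,18-bis(TBS-oxy)labda-8(17),13-dien-15-ol, via O-diisopinocampheylborinate 13 (not isolated)
Conditions: 12, LiN(c-Hex)2, (+)-Ipc2BOMe, Et2O, −95 °C; BF3·OEt2; 11, −95 → −78 °C; ethanolamine, rt
Reagents that add atoms: (+)-B-methoxydiisopinocampheylborane, COB([C@H]1C[C@H]2C[C@@H]([C@@H]1C)C2(C)C)[C@H]1C[C@H]2C[C@@H]([C@@H]1C)C2(C)C (its boron and terpene groups stay in 13 only)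
Why: In this Brown-type asymmetric allylboration with an in situ made (Z)-γ-chloroallylborane, the closed chair (Zimmerman–Traxler) transition state turns the Z geometry into the syn chlorohydrin, and the isopinocampheyl groups derived from (−)-α-pinene direct attack to the Re face of the aldehyde, so 15S and 5′S are set together under reagent control, independent of the remote decalin.

Step 10
Reactants: 14 syn-chlorohydrin; 15 acryloyl chloride
Product: 16 15-O-acrylate of 14
Conditions: i-Pr2NEt, CH2Cl2, −78 → 0 °C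
Reagents that add atoms: none
Why: O-Acylation with an acid chloride and a hindered amine base is too weakly basic to close the chlorohydrin to an epoxide and does not touch either stereocentre.

Step 11
Reactants: 16 15-O-acrylate of 14
Product: 17 (5S,6S)-5-chloro-4-methyl-6-[(13E)-labdadienyl]-5,6-dihydro-2H-pyran-2-one (5,6-cis; ring C6 = C15, ring C5 = C5′)
Conditions: Grubbs second-generation catalyst (cat.), CH2Cl2, 40 °C
Reagents that add atoms: none
Why: Ring-closing metathesis of the acrylate with the 1,1-disubstituted alkene gives a six-membered ring in which the new C3′=C4′ bond can only be Z, while the hindered C8(17) methylene and the trisubstituted C13=C14 bond are much poorer partners.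

Step 12
Reactants: 17 5,6-cis-5-chloro-δ-lactone
Product: 18 methyl (2Z)-3-[(2R,3S)-3-alkenyloxiran-2-yl]but-2-enoate, the cis-epoxide (15S,5′R) bearing the (13E)-labdadienyl chain
Conditions: NaOMe (1.05 equiv), MeOH–THF, −20 → 0 °C
Reagents that add atoms: sodium methoxide, C[O-].[Na+]
Why: In this transesterification followed by an intramolecular Williamson closure, methoxide opens the lactone at the acyl carbon and the released C15 alkoxide displaces the allylic chloride at C5′ from the rear (first inversion, S to R), which drains the equilibrium irreversibly to the cis-epoxide and keeps the Z geometry written by the ring.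

Step 13
Reactants: 18 cis-epoxy (Z)-enoate
Product: 20 6,18-bis-TBS ether of the target (15S,5′S), via lithium carboxylate 19 (not isolated)
Conditions: LiOH, THF–H2O, 0 °C → rt; then sat. aq NH4Cl, rt
Reagents that add atoms: lithium hydroxide, [Li+].[OH-]
Why: Hydroxide cleaves the methyl ester (BAc2) to the lithium carboxylate 19, whose oxygen is held by the Z C3′=C4′ bond next to C5′ and displaces the epoxide oxygen from the rear (intramolecular SN2), and the C15 alkoxide set free is protonated by the aqueous buffer. The closest known reaction type is the stereospecific lactonisation of (Z)-γ,δ-epoxy-α,β-unsaturated esters and acids to 5-(1-hydroxyalkyl)butenolides. One ring is closed, the five-membered furanone, in the 5-exo-tet mode. No centre is made from a flat atom: C5′ is inverted (R in 18, S in 20) and C15 keeps its C–O bond (S), so the cis-epoxide can give only the syn (threo) hydroxy lactone, whereas a trans-epoxide would give the anti isomer. The step needs attack at C5′ (5-exo) and not at the allylic C15 (6-endo): the acid-free medium keeps C15 free of cationic character, and the short planar tether can line up only with the C5′–O bond. The buffered water keeps the C15 oxygen protonated, which should suppress retro-vinylogous aldol cleavage and C5′ epimerisation, and the isolated alkenes and silyl ethers are inert.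

Step 14
Reactants: 20 6,18-bis-TBS ether of the target
Product: 21 target CNP0221530.1
Conditions: HF·pyridine, pyridine–THF, 0 °C → rt
Reagents that add atoms: none
Why: Buffered fluoride desilylation removes both silyl ethers without the base that would epimerise C5′ and without the strong acid that would ionise the allylic C15 alcohol.

Compound list
1 | (+)-larixol, labda-8(17),14-diene-6α,13S-diol | C=C1C[C@H](O)[C@H]2C(C)(C)CCC[C@]2(C)[C@H]1CC[C@](C)(O)C=C | starting material
2 | 6α-hydroxy-14,15-dinorlabd-8(17)-en-13-one | C=C1C[C@H](O)[C@H]2C(C)(C)CCC[C@]2(C)[C@H]1CCC(C)=O | intermediate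
3 | 6α-nitrite ester of 2 | C=C1C[C@H](ON=O)[C@H]2C(C)(C)CCC[C@]2(C)[C@H]1CCC(C)=O | intermediate
4 | 6α-hydroxy-18-nitrooxy-14,15-dinorlabd-8(17)-en-13-one | C=C1C[C@H](O)[C@H]2[C@](C)(CO[N+](=O)[O-])CCC[C@]2(C)[C@H]1CCC(C)=O | intermediate
5 | 6α,18-dihydroxy-14,15-dinorlabd-8(17)-en-13-one | C=C1C[C@H](O)[C@H]2[C@](C)(CO)CCC[C@]2(C)[C@H]1CCC(C)=O | intermediate
6 | 6α,18-bis(TBS-oxy)-14,15-dinorlabd-8(17)-en-13-one | C=C1C[C@H](O[Si](C)(C)C(C)(C)C)[C@H]2[C@](C)(CO[Si](C)(C)C(C)(C)C)CCC[C@]2(C)[C@H]1CCC(C)=O | intermediate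
7 | enol diethyl phosphate of 6 (terminal C=CH2) | C=C1C[C@H](O[Si](C)(C)C(C)(C)C)[C@H]2[C@](C)(CO[Si](C)(C)C(C)(C)C)CCC[C@]2(C)[C@H]1CCC(=C)OP(=O)(OCC)OCC | intermediate
8 | terminal alkyne (9β-CH2CH2C≡CH) | C=C1C[C@H](O[Si](C)(C)C(C)(C)C)[C@H]2[C@](C)(CO[Si](C)(C)C(C)(C)C)CCC[C@]2(C)[C@H]1CCC#C | intermediate
9 | (E)-alkenyl(dimethyl)alane | C=C1C[C@H](O[Si](C)(C)C(C)(C)C)[C@H]2[C@](C)(CO[Si](C)(C)C(C)(C)C)CCC[C@]2(C)[C@H]1CC/C(C)=C/[Al](C)C | intermediate
10 | (13E)-6α,18-bis(TBS-oxy)labda-8(17),13-dien-15-ol | C=C1C[C@H](O[Si](C)(C)C(C)(C)C)[C@H]2[C@](C)(CO[Si](C)(C)C(C)(C)C)CCC[C@]2(C)[C@H]1CC/C(C)=C/CO | intermediate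
11 | (13E)-6α,18-bis(TBS-oxy)labda-8(17),13-dien-15-al | C=C1C[C@H](O[Si](C)(C)C(C)(C)C)[C@H]2[C@](C)(CO[Si](C)(C)C(C)(C)C)CCC[C@]2(C)[C@H]1CC/C(C)=C/C=O | intermediate
12 | methallyl chloride (3-chloro-2-methylprop-1-ene) | C=C(C)CCl | starting material
13 | O-diisopinocampheylborinate of 14 | C=C1C[C@H](O[Si](C)(C)C(C)(C)C)[C@H]2[C@](C)(CO[Si](C)(C)C(C)(C)C)CCC[C@]2(C)[C@H]1CC/C(C)=C/[C@H](OB([C@H]1C[C@H]2C[C@@H]([C@@H]1C)C2(C)C)[C@H]1C[C@H]2C[C@@H]([C@@H]1C)C2(C)C)[C@@H](Cl)C(C)=C | intermediate
14 | syn-chlorohydrin (15S,5′S) | C=C1C[C@H](O[Si](C)(C)C(C)(C)C)[C@H]2[C@](C)(CO[Si](C)(C)C(C)(C)C)CCC[C@]2(C)[C@H]1CC/C(C)=C/[C@H](O)[C@@H](Cl)C(C)=C | intermediate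
15 | acryloyl chloride | C=CC(=O)Cl | starting material
16 | 15-O-acrylate of 14 | C=C1C[C@H](O[Si](C)(C)C(C)(C)C)[C@H]2[C@](C)(CO[Si](C)(C)C(C)(C)C)CCC[C@]2(C)[C@H]1CC/C(C)=C/[C@H](OC(=O)C=C)[C@@H](Cl)C(C)=C | intermediate
17 | (5S,6S)-5-chloro-4-methyl-6-alkenyl-5,6-dihydro-2H-pyran-2-one (5,6-cis) | C=C1C[C@H](O[Si](C)(C)C(C)(C)C)[C@H]2[C@](C)(CO[Si](C)(C)C(C)(C)C)CCC[C@]2(C)[C@H]1CC/C(C)=C/[C@@H]1OC(=O)C=C(C)[C@@H]1Cl | intermediate
18 | methyl (Z)-cis-epoxy enoate (15S,5′R) | C=C1C[C@H](O[Si](C)(C)C(C)(C)C)[C@H]2[C@](C)(CO[Si](C)(C)C(C)(C)C)CCC[C@]2(C)[C@H]1CC/C(C)=C/[C@@H]1O[C@@H]1/C(C)=C\C(=O)OC | intermediate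
19 | lithium (Z)-cis-epoxy enoate | C=C1C[C@H](O[Si](C)(C)C(C)(C)C)[C@H]2[C@](C)(CO[Si](C)(C)C(C)(C)C)CCC[C@]2(C)[C@H]1CC/C(C)=C/[C@@H]1O[C@@H]1/C(C)=C\C(=O)[O-].[Li+] | intermediate
20 | 6,18-bis-TBS ether of the target (15S,5′S) | C=C1C[C@H](O[Si](C)(C)C(C)(C)C)[C@H]2[C@](C)(CO[Si](C)(C)C(C)(C)C)CCC[C@]2(C)[C@H]1CC/C(C)=C/[C@H](O)[C@H]1OC(=O)C=C1C | intermediate
21 | CNP0221530.1 | C=C1C[C@H](O)[C@H]2[C@](C)(CO)CCC[C@]2(C)[C@H]1CC/C(C)=C/[C@H](O)[C@H]1OC(=O)C=C1C | target

Total step count: 14. Longest linear sequence: 14 (fully linear from 1).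

Steps most likely to fail

Step 3. The 6-alkoxyl radical may fragment along C6–C7, which is homoallylic to C8(17), and nitrogen oxides may add to that alkene; both compete with the 1,5-hydrogen transfer. The fallback sets out from 2 and comes back at 5, and it masks the alkene first. mCPBA gives the 8α,17-epoxy alcohol F1, and nitrite exchange then gives the epoxy nitrite F2. Photolysis under O2 gives the epoxy 18-nitrate F3. Zn/NaI in AcOH–NaOAc then reduces the nitrate and deoxygenates the epoxide through its iodohydrin (Cornforth-type), which returns 5.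

Step 12. Methoxide may act as a base on the acidic γ-hydrogen at C5′. This would cause vinylogous E1cB opening of the lactone, loss of HCl towards the 2-pyranone, or epimerisation of C5′ before the epoxide closes. The cis-divinyl epoxide must also be kept cold to avoid a Cope-type rearrangement. The fallback sets out from 17 and comes back at 20, and it removes the carbonyl before any base is used.
- Excess DIBAL-H gives the (Z)-chloro diol F4.
- K2CO3/MeOH closes the (Z)-cis-epoxy allylic alcohol F5.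
- MnO2 gives the (Z)-cis-epoxy enal F6.
- Pinnick oxidation gives the cis-epoxy acid F7, which closes O1′–C5′ in the phosphate buffer to give 20.

Step 13. Hydrolysis of the hindered enoate may be slow. That would leave time for external hydroxide to open the epoxide, for 6-endo opening at C15, or for translactonisation and retro-vinylogous aldol cleavage of the product. The fallback sets out from 18 and comes back at 21, and it makes the same bond with an alkoxide at a lower oxidation level.
- DIBAL-H reduces 18 to the (Z)-cis-epoxy allylic alcohol F5.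
- NaH triggers 5-exo-tet opening, with the same inversion, to the 2,5-dihydrofuran carbinol F8.
- TESCl gives the 15-O-TES dihydrofuran F9.
- CrO3·3,5-dimethylpyrazole oxidises the ring O–CH2 to the 15-O-TES butenolide F10.
- HF·pyridine removes all three silyl groups to give 21.

Further compounds
F1 | step 3 | 8α,17-epoxy-6α-hydroxy-14,15-dinorlabdan-13-one | C1O[C@@]12C[C@H](O)[C@H]3C(C)(C)CCC[C@]3(C)[C@H]2CCC(C)=O
F2 | step 3 | 6α-nitrite ester of F1 | C1O[C@@]12C[C@H](ON=O)[C@H]3C(C)(C)CCC[C@]3(C)[C@H]2CCC(C)=O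
F3 | step 3 | 8α,17-epoxy-6α-hydroxy-18-nitrooxy-14,15-dinorlabdan-13-one | C1O[C@@]12C[C@H](O)[C@H]3[C@](C)(CO[N+](=O)[O-])CCC[C@]3(C)[C@H]2CCC(C)=O
F4 | step 12 | (Z)-chloro diol (15S,5′S) | C=C1C[C@H](O[Si](C)(C)C(C)(C)C)[C@H]2[C@](C)(CO[Si](C)(C)C(C)(C)C)CCC[C@]2(C)[C@H]1CC/C(C)=C/[C@H](O)[C@@H](Cl)/C(C)=C\CO
F5 | step 12 | (Z)-cis-epoxy allylic alcohol (15S,5′R) | C=C1C[C@H](O[Si](C)(C)C(C)(C)C)[C@H]2[C@](C)(CO[Si](C)(C)C(C)(C)C)CCC[C@]2(C)[C@H]1CC/C(C)=C/[C@@H]1O[C@@H]1/C(C)=C\CO
F6 | step 12 | (Z)-cis-epoxy enal | C=C1C[C@H](O[Si](C)(C)C(C)(C)C)[C@H]2[C@](C)(CO[Si](C)(C)C(C)(C)C)CCC[C@]2(C)[C@H]1CC/C(C)=C/[C@@H]1O[C@@H]1/C(C)=C\C=O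
F7 | step 12 | (Z)-cis-epoxy enoic acid | C=C1C[C@H](O[Si](C)(C)C(C)(C)C)[C@H]2[C@](C)(CO[Si](C)(C)C(C)(C)C)CCC[C@]2(C)[C@H]1CC/C(C)=C/[C@@H]1O[C@@H]1/C(C)=C\C(=O)O
F8 | step 13 | 2,5-dihydrofuran carbinol (15S,5′S) | C=C1C[C@H](O[Si](C)(C)C(C)(C)C)[C@H]2[C@](C)(CO[Si](C)(C)C(C)(C)C)CCC[C@]2(C)[C@H]1CC/C(C)=C/[C@H](O)[C@H]1OCC=C1C
F9 | step 13 | 15-O-TES ether of F8 | C=C1C[C@H](O[Si](C)(C)C(C)(C)C)[C@H]2[C@](C)(CO[Si](C)(C)C(C)(C)C)CCC[C@]2(C)[C@H]1CC/C(C)=C/[C@H](O[Si](CC)(CC)CC)[C@H]1OCC=C1C
F10 | step 13 | 15-O-TES-6,18-bis-TBS ether of the target | C=C1C[C@H](O[Si](C)(C)C(C)(C)C)[C@H]2[C@](C)(CO[Si](C)(C)C(C)(C)C)CCC[C@]2(C)[C@H]1CC/C(C)=C/[C@H](O[Si](CC)(CC)CC)[C@H]1OC(=O)C=C1C
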